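**Retrosynthetic overview**

1. The target is a bicyclo[3.2.1]oct-3-ene-2,8-dione. Its six-membered ring C1–C2–C3–C4–C5–C8 carries oxygen, or the trace of it, on every second carbon (ketone C-2, ketone C-8, former ketone C-4 now part of C3=C4). It is a resorcinol-type triketide ring held in its diketo form because C-1 and C-5 are tied by the C6–C7 bridge, and this pattern is what lets a Claisen acylation and an aldol condensation build it.
2. Key disconnections: C8–C1 (acylation of a methyl ketone at its inner α-carbon by an acylketene) and C3=C4 (aldol condensation of the acetyl methyl group with the cinnamoyl ketone). Together they open both rings to an acyclic tert-butyl cinnamoylacetate that carries a 1,2-diaryl-4-oxopentyl chain on its C-2. Forward ring order: cyclopentanone first, then the cyclohexenone (and with it the seven-membered ring).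
3. C-7 is set by rhodium-catalysed asymmetric 1,4-arylation of a methyl enone, and C-6 by palladium-catalysed asymmetric allylic alkylation of the β-keto ester with a γ-carbonate enone. C-1 and C-5 are relayed from these two centres in the key step.
4. Building blocks: 3,5-dihydroxybenzaldehyde (vinyl addition, carbonate, cross-metathesis with methyl vinyl ketone), methyl 4-hydroxycinnamate (crossed Claisen with tert-butyl acetate) and 4-hydroxyphenylboronic acid pinacol ester. All phenols travel as triisopropylsilyl ethers and are freed last with buffered fluoride.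

Key step: step 9

Remark: TIPS = triisopropylsilyl and TIPSO = triisopropylsilyloxy; the ligand antipode that gives 13 in step 6 is chosen from the two commercial ones by a test run; the ligand antipode named in step 8 is the one expected to give the configuration shown, and the other commercial antipode is to be taken if a test run shows the opposite facial sense.

**Route**

Step 1
Reactants: 1 3,5-dihydroxybenzaldehyde
Product: 2 3,5-bis(TIPSO)benzaldehyde
Conditions: TIPSCl (2.4 equiv), imidazole (5 equiv), DMF, rt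
Reagents that add atoms: triisopropylsilyl chloride, CC(C)[Si](Cl)(C(C)C)C(C)C
Why: Imidazole-promoted silylation of both phenols (standard silyl ether formation); the bulky silyl groups are chosen to survive base, heat and acid later and to shield the resorcinol ring from electrophiles.

Step 2
Reactants: 2 3,5-bis(TIPSO)benzaldehyde; 3 vinylmagnesium bromide
Product: 5 rac-1-[3,5-bis(TIPSO)phenyl]prop-2-en-1-yl methyl carbonate, via bromomagnesium alkoxide 4 (not isolated)
Conditions: 3 (1.2 equiv), THF, −78 to 0 °C; then ClCO2Me (1.5 equiv), 0 °C to rt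
Reagents that add atoms: methyl chloroformate, COC(=O)Cl
Why: Grignard 1,2-addition to the aldehyde and acylation of the alkoxide in the same flask should give the branched allylic carbonate; the new centre is racemic on purpose, since step 6 is meant to funnel both enantiomers into one.

Step 3
Reactants: 5 rac-1-[3,5-bis(TIPSO)phenyl]prop-2-en-1-yl methyl carbonate; 6 methyl vinyl ketone (but-3-en-2-one)
Product: 7 rac-(2E)-1-[3,5-bis(TIPSO)phenyl]-4-oxopent-2-en-1-yl methyl carbonate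
Conditions: 6 (4 equiv), RuCl2(H2IMes)(=CH-C6H4-2-O-i-Pr) (second-generation Hoveyda–Grubbs catalyst, 5 mol%), CH2Cl2, 40 °C
Reagents that add atoms: none
Why: Olefin cross-metathesis of a terminal alkene with an excess of an electron-poor enone that homodimerises slowly should give the (E)-enone; at this stage no second alkene is present that could ring-close.

Step 4
Reactants: 8 methyl (2E)-3-(4-hydroxyphenyl)prop-2-enoate
Product: 9 methyl (2E)-3-[4-(TIPSO)phenyl]prop-2-enoate
Conditions: TIPSCl (1.2 equiv), imidazole (2.5 equiv), DMF, rt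
Reagents that add atoms: triisopropylsilyl chloride, CC(C)[Si](Cl)(C(C)C)C(C)C
Why: Standard phenol silylation; the ester and the alkene are untouched.

Step 5
Reactants: 10 tert-butyl acetate; 9 methyl (2E)-3-[4-(TIPSO)phenyl]prop-2-enoate
Product: 12 tert-butyl (4E)-3-oxo-5-[4-(TIPSO)phenyl]pent-4-enoate, via lithium enolate 11 (not isolated)
Conditions: 10 (2.2 equiv), LiN(i-Pr)2 (2.2 equiv, commercial solution), THF, −78 °C; then 9 (1 equiv), −78 to −20 °C; aq. HCl
Reagents that add atoms: none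
Why: Crossed Claisen condensation of a lithium ester enolate with a non-enolisable ester; the second equivalent of enolate deprotonates the β-keto ester formed and so pulls the equilibrium, and at low temperature attack at the carbonyl is expected to beat conjugate addition.

Step 6
Reactants: 7 rac-(2E)-1-[3,5-bis(TIPSO)phenyl]-4-oxopent-2-en-1-yl methyl carbonate; 12 tert-butyl (4E)-3-oxo-5-[4-(TIPSO)phenyl]pent-4-enoate
Product: 13 tert-butyl (4E)-2-[(1S,2E)-1-[3,5-bis(TIPSO)phenyl]-4-oxopent-2-en-1-yl]-3-oxo-5-[4-(TIPSO)phenyl]pent-4-enoate (both C-2 epimers)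
Conditions: Pd2(dba)3·CHCl3 (2.5 mol%), DACH-phenyl Trost ligand (7.5 mol%, antipode giving the (1′S) product), 12 (1.05 equiv), CH2Cl2, 0 °C to rt
Reagents that add atoms: none
Why: Tsuji–Trost asymmetric allylic alkylation: ionisation of either enantiomer of 7 gives a 1-acyl-3-aryl-π-allylpalladium complex whose faces can interconvert through the oxygen-bound dienolate, the methoxide set free deprotonates 12, and the soft enolate should attack the benzylic terminus remote from the acyl group (conjugation is kept) on the face chosen by the ligand, so C-1′ is set (S) by catalyst control in a dynamic kinetic asymmetric transformation; C-2 stays epimeric, which is harmless because it is enolisable until step 9.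

Step 7
Reactants: 14 4-(4,4,5,5-tetramethyl-1,3,2-dioxaborolan-2-yl)phenol
Product: 15 4,4,5,5-tetramethyl-2-[4-(TIPSO)phenyl]-1,3,2-dioxaborolane
Conditions: TIPSCl (1.2 equiv), imidazole (2.5 equiv), DMF, rt
Reagents that add atoms: triisopropylsilyl chloride, CC(C)[Si](Cl)(C(C)C)C(C)C
Why: Standard phenol silylation; the pinacol boronate is stable to these conditions.

Step 8
Reactants: 13 tert-butyl (4E)-2-[(1S,2E)-1-[3,5-bis(TIPSO)phenyl]-4-oxopent-2-en-1-yl]-3-oxo-5-[4-(TIPSO)phenyl]pent-4-enoate; 15 4,4,5,5-tetramethyl-2-[4-(TIPSO)phenyl]-1,3,2-dioxaborolane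
Product: 16 tert-butyl (4E)-2-[(1S,2R)-1-[3,5-bis(TIPSO)phenyl]-4-oxo-2-[4-(TIPSO)phenyl]pentyl]-3-oxo-5-[4-(TIPSO)phenyl]pent-4-enoate (both C-2 epimers)
Conditions: 15 (2 equiv), [RhCl(C2H4)2]2 (2.5 mol%), (R,R)-2,5-diphenylbicyclo[2.2.2]octa-2,5-diene (5.5 mol%), K3PO4 (1 equiv), dioxane/H2O 10:1, 50 °C
Reagents that add atoms: none
Why: Hayashi–Miyaura reaction: the arylrhodium species should add to the β-carbon (C-2′) of the methyl enone on its Si face under control of the chiral diene, giving the (2′R) centre (the pair C-1′/C-2′ becomes the trans-diaryl unit of the five-membered ring), and water protonates the rhodium enolate; the cinnamoyl enone should be spared because under the basic conditions it sits in the β-keto ester enolate and carries an electron-rich β-aryl group.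

Step 9
Reactants: 16 tert-butyl (4E)-2-[(1S,2R)-1-[3,5-bis(TIPSO)phenyl]-4-oxo-2-[4-(TIPSO)phenyl]pentyl]-3-oxo-5-[4-(TIPSO)phenyl]pent-4-enoate
Product: 20 (1R,5S,6S,7S)-6-[3,5-bis(TIPSO)phenyl]-7-[4-(TIPSO)phenyl]-4-[(E)-2-[4-(TIPSO)phenyl]ethenyl]bicyclo[3.2.1]oct-3-ene-2,8-dione, via acylketene 17 (not isolated), via triketone 18 (not isolated), via ketol 19 (not isolated)
Conditions: xylenes (0.005 M), 130 °C, N2 stream (−t-BuOH); then (+)-camphor-10-sulfonic acid (0.3 equiv), 4 Å MS, 90 °C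
Reagents that add atoms: none
Why: Proposed new method: at 130 °C the tert-butyl β-keto ester should lose tert-butanol by the known retro-ene path to give acylketene 17, in which C-2 no longer carries an acidic hydrogen and the future C-8 is a strong acylating carbon; the enol of the methyl ketone is expected to attack it through its inner carbon (future C-1) in a 5-(enolexo)-exo-dig closure that forms the C8–C1 bond and the cyclopentanone of 18, and the added acid then promotes a 6-(enolendo)-exo-trig aldol addition of the acetyl methyl carbon (future C-3) to the cinnamoyl carbonyl (future C-4), followed by irreversible loss of water from ketol 19, which closes the six-membered (and with it the seven-membered) ring. The closest known reaction types are the thermolysis of tert-butyl β-keto esters and dioxinones to acylketenes that are captured by alcohols, amines, enamines or enol ethers, the biomimetic aldol cyclisation of the resulting polycarbonyl chains to resorcinols, and the aldol condensation that ends a Robinson annulation; not yet shown is capture of the ketene at carbon by a plain ketone enol and a polyketide-type closure whose product cannot aromatise. Carbon instead of oxygen acylation, and attack by the inner instead of the methyl α-carbon, should be secured by ring size (five atoms against seven), and the usual [4+2] outlet of acylketenes with enols is closed because it would need a double bond at the future bridgehead C-5. C-1 and C-5 are enolisable in 18 and are fixed only in the aldol closure: they must become cis to each other for the bridge to form, and the bridge is expected on the ring face anti to the C-6 aryl group, because the attacked carbon C-4 turns into a crowded carbinol next to C-6 while the acetyl carbon next to the cis C-7 aryl group stays trigonal, so both new centres are set by substrate control from C-6 and C-7. The other reactions open to 18 (enolisation, oxa-Michael closure to a dihydropyranone, 6-endo addition of C-1 to the styryl terminus) are reversible and should drain into 20, high dilution is meant to suppress ketene dimerisation, and the bulky silyl ethers are meant to keep the resorcinol ring from being acylated.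

Step 10
Reactants: 20 (1R,5S,6S,7S)-6-[3,5-bis(TIPSO)phenyl]-7-[4-(TIPSO)phenyl]-4-[(E)-2-[4-(TIPSO)phenyl]ethenyl]bicyclo[3.2.1]oct-3-ene-2,8-dione
Product: 21 (1R,5S,6S,7S)-6-(3,5-dihydroxyphenyl)-7-(4-hydroxyphenyl)-4-[(E)-2-(4-hydroxyphenyl)ethenyl]bicyclo[3.2.1]oct-3-ene-2,8-dione
Conditions: n-Bu4NF (4.4 equiv), AcOH (4.4 equiv), THF, 0 °C
Reagents that add atoms: none
Why: Fluoride cleaves the four aryl silyl ethers; acetic acid buffers the phenoxides so that the non-enolisable β-diketone is not opened by retro-Claisen attack, and no stereocentre is touched.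

**Compound list**

1 | 3,5-dihydroxybenzaldehyde | O=Cc1cc(O)cc(O)c1 | starting material
2 | 3,5-bis(TIPSO)benzaldehyde | O=Cc1cc(O[Si](C(C)C)(C(C)C)C(C)C)cc(O[Si](C(C)C)(C(C)C)C(C)C)c1 | intermediate
3 | vinylmagnesium bromide | C=C[Mg]Br | starting material
4 | bromomagnesium 1-[3,5-bis(TIPSO)phenyl]prop-2-en-1-olate (racemic) | C=CC(O[Mg]Br)c1cc(O[Si](C(C)C)(C(C)C)C(C)C)cc(O[Si](C(C)C)(C(C)C)C(C)C)c1 | intermediate
5 | rac-1-[3,5-bis(TIPSO)phenyl]prop-2-en-1-yl methyl carbonate | C=CC(OC(=O)OC)c1cc(O[Si](C(C)C)(C(C)C)C(C)C)cc(O[Si](C(C)C)(C(C)C)C(C)C)c1 | intermediate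
6 | methyl vinyl ketone (but-3-en-2-one) | C=CC(C)=O | starting material
7 | rac-(2E)-1-[3,5-bis(TIPSO)phenyl]-4-oxopent-2-en-1-yl methyl carbonate | CC(=O)/C=C/C(OC(=O)OC)c1cc(O[Si](C(C)C)(C(C)C)C(C)C)cc(O[Si](C(C)C)(C(C)C)C(C)C)c1 | intermediate
8 | methyl (2E)-3-(4-hydroxyphenyl)prop-2-enoate | COC(=O)/C=C/c1ccc(O)cc1 | starting material
9 | methyl (2E)-3-[4-(TIPSO)phenyl]prop-2-enoate | COC(=O)/C=C/c1ccc(O[Si](C(C)C)(C(C)C)C(C)C)cc1 | intermediate
10 | tert-butyl acetate | CC(=O)OC(C)(C)C | starting material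
11 | lithium 1-tert-butoxyethen-1-olate (lithium enolate of 10) | C=C(O[Li])OC(C)(C)C | intermediate
12 | tert-butyl (4E)-3-oxo-5-[4-(TIPSO)phenyl]pent-4-enoate | CC(C)(C)OC(=O)CC(=O)/C=C/c1ccc(O[Si](C(C)C)(C(C)C)C(C)C)cc1 | intermediate
13 | tert-butyl (4E)-2-[(1S,2E)-1-[3,5-bis(TIPSO)phenyl]-4-oxopent-2-en-1-yl]-3-oxo-5-[4-(TIPSO)phenyl]pent-4-enoate (C-2 epimers) | CC(=O)/C=C/[C@H](c1cc(O[Si](C(C)C)(C(C)C)C(C)C)cc(O[Si](C(C)C)(C(C)C)C(C)C)c1)C(C(=O)OC(C)(C)C)C(=O)/C=C/c1ccc(O[Si](C(C)C)(C(C)C)C(C)C)cc1 | intermediate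
14 | 4-(4,4,5,5-tetramethyl-1,3,2-dioxaborolan-2-yl)phenol | CC1(C)OB(c2ccc(O)cc2)OC1(C)C | starting material
15 | 4,4,5,5-tetramethyl-2-[4-(TIPSO)phenyl]-1,3,2-dioxaborolane | CC1(C)OB(c2ccc(O[Si](C(C)C)(C(C)C)C(C)C)cc2)OC1(C)C | intermediate
16 | tert-butyl (4E)-2-[(1S,2R)-1-[3,5-bis(TIPSO)phenyl]-4-oxo-2-[4-(TIPSO)phenyl]pentyl]-3-oxo-5-[4-(TIPSO)phenyl]pent-4-enoate (C-2 epimers) | CC(=O)C[C@@H](c1ccc(O[Si](C(C)C)(C(C)C)C(C)C)cc1)[C@H](c1cc(O[Si](C(C)C)(C(C)C)C(C)C)cc(O[Si](C(C)C)(C(C)C)C(C)C)c1)C(C(=O)OC(C)(C)C)C(=O)/C=C/c1ccc(O[Si](C(C)C)(C(C)C)C(C)C)cc1 | intermediate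
17 | (4E)-2-[(1R,2R)-1-[3,5-bis(TIPSO)phenyl]-4-oxo-2-[4-(TIPSO)phenyl]pentyl]-5-[4-(TIPSO)phenyl]penta-1,4-diene-1,3-dione (acylketene; same spatial arrangement as 16, the descriptor at C-1′ changes by ranking only) | CC(=O)C[C@@H](c1ccc(O[Si](C(C)C)(C(C)C)C(C)C)cc1)[C@H](c1cc(O[Si](C(C)C)(C(C)C)C(C)C)cc(O[Si](C(C)C)(C(C)C)C(C)C)c1)C(=C=O)C(=O)/C=C/c1ccc(O[Si](C(C)C)(C(C)C)C(C)C)cc1 | intermediate
18 | (3S,4S)-2-acetyl-4-[3,5-bis(TIPSO)phenyl]-3-[4-(TIPSO)phenyl]-5-[(2E)-3-[4-(TIPSO)phenyl]prop-2-enoyl]cyclopentan-1-one (C-2 and C-5 epimers and enol forms) | CC(=O)C1C(=O)C(C(=O)/C=C/c2ccc(O[Si](C(C)C)(C(C)C)C(C)C)cc2)[C@@H](c2cc(O[Si](C(C)C)(C(C)C)C(C)C)cc(O[Si](C(C)C)(C(C)C)C(C)C)c2)[C@@H]1c1ccc(O[Si](C(C)C)(C(C)C)C(C)C)cc1 | intermediate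
19 | (1R,5S,6S,7S)-6-[3,5-bis(TIPSO)phenyl]-4-hydroxy-7-[4-(TIPSO)phenyl]-4-[(E)-2-[4-(TIPSO)phenyl]ethenyl]bicyclo[3.2.1]octane-2,8-dione (C-4 epimers) | O=C1CC(O)(/C=C/c2ccc(O[Si](C(C)C)(C(C)C)C(C)C)cc2)[C@H]2C(=O)[C@@H]1[C@@H](c1ccc(O[Si](C(C)C)(C(C)C)C(C)C)cc1)[C@@H]2c1cc(O[Si](C(C)C)(C(C)C)C(C)C)cc(O[Si](C(C)C)(C(C)C)C(C)C)c1 | intermediate
20 | (1R,5S,6S,7S)-6-[3,5-bis(TIPSO)phenyl]-7-[4-(TIPSO)phenyl]-4-[(E)-2-[4-(TIPSO)phenyl]ethenyl]bicyclo[3.2.1]oct-3-ene-2,8-dione | O=C1C=C(/C=C/c2ccc(O[Si](C(C)C)(C(C)C)C(C)C)cc2)[C@H]2C(=O)[C@@H]1[C@@H](c1ccc(O[Si](C(C)C)(C(C)C)C(C)C)cc1)[C@@H]2c1cc(O[Si](C(C)C)(C(C)C)C(C)C)cc(O[Si](C(C)C)(C(C)C)C(C)C)c1 | intermediate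
21 | (1R,5S,6S,7S)-6-(3,5-dihydroxyphenyl)-7-(4-hydroxyphenyl)-4-[(E)-2-(4-hydroxyphenyl)ethenyl]bicyclo[3.2.1]oct-3-ene-2,8-dione | O=C1C=C(/C=C/c2ccc(O)cc2)[C@H]2C(=O)[C@@H]1[C@@H](c1ccc(O)cc1)[C@@H]2c1cc(O)cc(O)c1 | target

**Totals**

Total step count: 10. Longest linear sequence: 7 steps (steps 1, 2, 3, 6, 8, 9, 10, from 3,5-dihydroxybenzaldehyde).

**Steps most likely to fail**

Step 9 (bears the label). What may go wrong: the acylketene may be consumed by paths other than bond formation at the future C-1 (acylation at the enol oxygen, acylation of the silylated resorcinol ring, dimerisation), so that triketone 18 never forms. The fallback uses known reactions only: the five-membered ring is closed from its other side and the acetyl group is added last. It sets out from carbonate 5.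
- Cross-metathesis of 5 with methyl acrylate (catalyst of step 3) should give methyl (2E)-4-[3,5-bis(TIPSO)phenyl]-4-[(methoxycarbonyl)oxy]but-2-enoate F1.
- Tsuji–Trost alkylation of 12 with F1 under the conditions of step 6 should give tert-butyl (4E)-2-[(1S,2E)-1-[3,5-bis(TIPSO)phenyl]-4-methoxy-4-oxobut-2-en-1-yl]-3-oxo-5-[4-(TIPSO)phenyl]pent-4-enoate F2.
- Rhodium-catalysed 1,4-addition of 15 as in step 8 should give tert-butyl (4E)-2-[(1S,2R)-1-[3,5-bis(TIPSO)phenyl]-4-methoxy-4-oxo-2-[4-(TIPSO)phenyl]butyl]-3-oxo-5-[4-(TIPSO)phenyl]pent-4-enoate F3.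
- p-TsOH in toluene at 80 °C removes the tert-butyl group to give (4E)-2-[(1S,2R)-1-[3,5-bis(TIPSO)phenyl]-4-methoxy-4-oxo-2-[4-(TIPSO)phenyl]butyl]-3-oxo-5-[4-(TIPSO)phenyl]pent-4-enoic acid F4 (not isolated), which decarboxylates to methyl (3R,4R,7E)-4-[3,5-bis(TIPSO)phenyl]-6-oxo-3-[4-(TIPSO)phenyl]-8-[4-(TIPSO)phenyl]oct-7-enoate F5.
- KO-t-Bu in THF effects the classical Dieckmann-type cyclisation of this ε-keto ester (the only enolisable carbon of the styryl ketone attacks the methyl ester) to (3S,4R)-3-[3,5-bis(TIPSO)phenyl]-4-[4-(TIPSO)phenyl]-2-[(2E)-3-[4-(TIPSO)phenyl]prop-2-enoyl]cyclopentan-1-one F6.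
- The dianion of F6 (LiN(i-Pr)2, 2.2 equiv) can carry its second charge only at the ring CH2 and is acylated there by N-methoxy-N-methylacetamide (γ-acylation of a β-diketone dianion).

This gives triketone 18, where the fallback comes back to the route; 18 is then closed to 20 under the acid stage of step 9.

Step 6. What may go wrong: the two faces of the allyl intermediate may exchange more slowly than the enolate attacks, or the ligand may not tell them apart, so that 13 forms with low enantiomeric purity; attack at the acyl-bearing terminus is a lesser risk. In the fallback the stereocentre comes from a resolved alcohol and is transferred by a stereospecific substitution. It sets out from aldehyde 2.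
- Addition of 3 with aqueous work-up gives racemic 1-[3,5-bis(TIPSO)phenyl]prop-2-en-1-ol F7.
- Candida antarctica lipase B and vinyl acetate are expected, by the usual empirical rule for secondary alcohols, to acetylate the (R)-alcohol, giving (1R)-1-[3,5-bis(TIPSO)phenyl]prop-2-en-1-yl acetate F8 and leaving (1S)-1-[3,5-bis(TIPSO)phenyl]prop-2-en-1-ol F9, which is set aside.
- Cross-metathesis of F8 with 6 as in step 3 gives (1R,2E)-1-[3,5-bis(TIPSO)phenyl]-4-oxopent-2-en-1-yl acetate F10.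
- Pd(PPh3)4 with 12 and NaH in THF should replace the acetate with net retention (two inversions).

This gives 13, where the fallback comes back to the route.

Step 8. What may go wrong: the β-keto ester may bind rhodium as a β-diketonate and stall transmetalation, or catalyst and substrate control may oppose each other and erode the diastereomer ratio at C-2′. In the fallback the acidic β-keto ester is first locked in a temporary ring that is also a ketene source. It sets out from 13.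
- Acetone, (CF3CO)2O and CF3CO2H at 0 °C to rt should convert the tert-butyl β-keto ester into 5-[(1R,2E)-1-[3,5-bis(TIPSO)phenyl]-4-oxopent-2-en-1-yl]-2,2-dimethyl-6-[(E)-2-[4-(TIPSO)phenyl]ethenyl]-4H-1,3-dioxin-4-one F11.
- The arylation of step 8 on F11, which has no acidic C–H and no chelating group left, should give 5-[(1R,2R)-1-[3,5-bis(TIPSO)phenyl]-4-oxo-2-[4-(TIPSO)phenyl]pentyl]-2,2-dimethyl-6-[(E)-2-[4-(TIPSO)phenyl]ethenyl]-4H-1,3-dioxin-4-one F12.
- Heating F12 at 110 °C in toluene releases acetone and the same acylketene 17.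

The fallback thus comes back to the route inside step 9, and hence at 20.

**Further compounds**

F1 | step 9 | methyl (2E)-4-[3,5-bis(TIPSO)phenyl]-4-[(methoxycarbonyl)oxy]but-2-enoate (racemic) | COC(=O)/C=C/C(OC(=O)OC)c1cc(O[Si](C(C)C)(C(C)C)C(C)C)cc(O[Si](C(C)C)(C(C)C)C(C)C)c1
F2 | step 9 | tert-butyl (4E)-2-[(1S,2E)-1-[3,5-bis(TIPSO)phenyl]-4-methoxy-4-oxobut-2-en-1-yl]-3-oxo-5-[4-(TIPSO)phenyl]pent-4-enoate | COC(=O)/C=C/[C@H](c1cc(O[Si](C(C)C)(C(C)C)C(C)C)cc(O[Si](C(C)C)(C(C)C)C(C)C)c1)C(C(=O)OC(C)(C)C)C(=O)/C=C/c1ccc(O[Si](C(C)C)(C(C)C)C(C)C)cc1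
F3 | step 9 | tert-butyl (4E)-2-[(1S,2R)-1-[3,5-bis(TIPSO)phenyl]-4-methoxy-4-oxo-2-[4-(TIPSO)phenyl]butyl]-3-oxo-5-[4-(TIPSO)phenyl]pent-4-enoate | COC(=O)C[C@@H](c1ccc(O[Si](C(C)C)(C(C)C)C(C)C)cc1)[C@H](c1cc(O[Si](C(C)C)(C(C)C)C(C)C)cc(O[Si](C(C)C)(C(C)C)C(C)C)c1)C(C(=O)OC(C)(C)C)C(=O)/C=C/c1ccc(O[Si](C(C)C)(C(C)C)C(C)C)cc1
F4 | step 9 | (4E)-2-[(1S,2R)-1-[3,5-bis(TIPSO)phenyl]-4-methoxy-4-oxo-2-[4-(TIPSO)phenyl]butyl]-3-oxo-5-[4-(TIPSO)phenyl]pent-4-enoic acid | COC(=O)C[C@@H](c1ccc(O[Si](C(C)C)(C(C)C)C(C)C)cc1)[C@H](c1cc(O[Si](C(C)C)(C(C)C)C(C)C)cc(O[Si](C(C)C)(C(C)C)C(C)C)c1)C(C(=O)O)C(=O)/C=C/c1ccc(O[Si](C(C)C)(C(C)C)C(C)C)cc1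
F5 | step 9 | methyl (3R,4R,7E)-4-[3,5-bis(TIPSO)phenyl]-6-oxo-3-[4-(TIPSO)phenyl]-8-[4-(TIPSO)phenyl]oct-7-enoate | COC(=O)C[C@@H](c1ccc(O[Si](C(C)C)(C(C)C)C(C)C)cc1)[C@H](c1cc(O[Si](C(C)C)(C(C)C)C(C)C)cc(O[Si](C(C)C)(C(C)C)C(C)C)c1)CC(=O)/C=C/c1ccc(O[Si](C(C)C)(C(C)C)C(C)C)cc1
F6 | step 9 | (3S,4R)-3-[3,5-bis(TIPSO)phenyl]-4-[4-(TIPSO)phenyl]-2-[(2E)-3-[4-(TIPSO)phenyl]prop-2-enoyl]cyclopentan-1-one | O=C1C[C@@H](c2ccc(O[Si](C(C)C)(C(C)C)C(C)C)cc2)[C@H](c2cc(O[Si](C(C)C)(C(C)C)C(C)C)cc(O[Si](C(C)C)(C(C)C)C(C)C)c2)C1C(=O)/C=C/c1ccc(O[Si](C(C)C)(C(C)C)C(C)C)cc1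
F7 | step 6 | rac-1-[3,5-bis(TIPSO)phenyl]prop-2-en-1-ol | C=CC(O)c1cc(O[Si](C(C)C)(C(C)C)C(C)C)cc(O[Si](C(C)C)(C(C)C)C(C)C)c1
F8 | step 6 | (1R)-1-[3,5-bis(TIPSO)phenyl]prop-2-en-1-yl acetate | C=C[C@@H](OC(C)=O)c1cc(O[Si](C(C)C)(C(C)C)C(C)C)cc(O[Si](C(C)C)(C(C)C)C(C)C)c1
F9 | step 6 | (1S)-1-[3,5-bis(TIPSO)phenyl]prop-2-en-1-ol | C=C[C@H](O)c1cc(O[Si](C(C)C)(C(C)C)C(C)C)cc(O[Si](C(C)C)(C(C)C)C(C)C)c1
F10 | step 6 | (1R,2E)-1-[3,5-bis(TIPSO)phenyl]-4-oxopent-2-en-1-yl acetate | CC(=O)/C=C/[C@@H](OC(C)=O)c1cc(O[Si](C(C)C)(C(C)C)C(C)C)cc(O[Si](C(C)C)(C(C)C)C(C)C)c1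
F11 | step 8 | 5-[(1R,2E)-1-[3,5-bis(TIPSO)phenyl]-4-oxopent-2-en-1-yl]-2,2-dimethyl-6-[(E)-2-[4-(TIPSO)phenyl]ethenyl]-4H-1,3-dioxin-4-one | CC(=O)/C=C/[C@H](c1cc(O[Si](C(C)C)(C(C)C)C(C)C)cc(O[Si](C(C)C)(C(C)C)C(C)C)c1)C1=C(/C=C/c2ccc(O[Si](C(C)C)(C(C)C)C(C)C)cc2)OC(C)(C)OC1=O
F12 | step 8 | 5-[(1R,2R)-1-[3,5-bis(TIPSO)phenyl]-4-oxo-2-[4-(TIPSO)phenyl]pentyl]-2,2-dimethyl-6-[(E)-2-[4-(TIPSO)phenyl]ethenyl]-4H-1,3-dioxin-4-one | CC(=O)C[C@@H](c1ccc(O[Si](C(C)C)(C(C)C)C(C)C)cc1)[C@H](c1cc(O[Si](C(C)C)(C(C)C)C(C)C)cc(O[Si](C(C)C)(C(C)C)C(C)C)c1)C1=C(/C=C/c2ccc(O[Si](C(C)C)(C(C)C)C(C)C)cc2)OC(C)(C)OC1=O
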